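**Retrosynthetic overview**
- The target comes from O-methylation of a tertiary o-quinol, which comes from catalyst-controlled allylboration of the C5 carbonyl of an o-quinone (sets C5).
- The o-quinone comes from ortho-oxygenation (C6) of a trans-2-aryl-3-methyl-2,3-dihydrobenzofuran-5-ol.
- That phenol comes from acid-triggered ring expansion of a cis-fused cyclobutane (bicyclo[4.2.0]octenedione), made by enantioselective stepwise [2+2] addition of (E)-methylisoeugenol to p-benzoquinone (sets C3, then C2 trans).
- (E)-Methylisoeugenol comes from Suzuki coupling of 4-bromoveratrole (from catechol) with (E)-propenylboronic acid.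
- Ring order: the aryl ring (catechol) and ring A (p-benzoquinone) are bought; the cyclobutane forms first and is expanded to ring B (dihydrofuran); ring A is dearomatised last.

Assumption: the sense of induction of the chiral catalyst in step 4 is assigned by analogy; both antipodes of each catalyst (steps 4 and 6) are available, and the antipode that gives the drawn configuration is used.

**Step 1**
Reactants: 1 benzene-1,2-diol (catechol)
Product: 2 1,2-dimethoxybenzene
Conditions: MeI (2.5 equiv), K2CO3, acetone, reflux
Reagents that add atoms: iodomethane, CI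
Why: Double Williamson etherification (SN2 of the catecholate on MeI) is routine on this substrate and creates no stereocentre.

**Step 2**
Reactants: 2 1,2-dimethoxybenzene
Product: 3 4-bromo-1,2-dimethoxybenzene
Conditions: NBS, MeCN, 0 °C → rt
Reagents that add atoms: N-bromosuccinimide, O=C1CCC(=O)N1Br
Why: Electrophilic aromatic bromination goes para to one methoxy group at the only unhindered activated position and stops at the monobromide.

**Step 3**
Reactants: 3 4-bromo-1,2-dimethoxybenzene; 4 (E)-prop-1-en-1-ylboronic acid
Product: 5 1,2-dimethoxy-4-[(1E)-prop-1-en-1-yl]benzene ((E)-methylisoeugenol)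
Conditions: Pd(dppf)Cl2 (3 mol%), K2CO3, 1,4-dioxane/H2O (4:1), 80 °C
Reagents that add atoms: none
Why: Suzuki–Miyaura cross-coupling transfers the alkenyl group with retention of double-bond geometry, so the E alkene needed for the trans C2/C3 relationship is fixed here.

**Step 4**
Reactants: 5 1,2-dimethoxy-4-[(1E)-prop-1-en-1-yl]benzene; 6 cyclohexa-2,5-diene-1,4-dione (p-benzoquinone, 1.5 equiv)
Product: 8 (2R,3R)-2-(3,4-dimethoxyphenyl)-3-methyl-2,3-dihydro-1-benzofuran-5-ol, via cyclobutanedione 7 (not isolated)
Conditions: (S)-1-(2-methylphenyl)-3,3-diphenyltetrahydro-1H,3H-pyrrolo[1,2-c][1,3,2]oxazaborole (20 mol%), HNTf2 (18 mol%), CH2Cl2, −78 °C, slow addition of 5; then CF3CO2H (10 mol%), −78 → 0 °C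
Reagents that add atoms: none
Why: Proposed new method: the oxazaborolidinium ion binds one carbonyl of 6 (B–O bond plus a C–H···O contact to the neighbouring vinyl hydrogen) and blocks one face, the electron-rich alkene 5 attacks a quinone carbon through its methyl-bearing carbon (Michael-type addition that sets C3), and the resulting boron enolate/benzylic cation pair collapses at −78 °C to the cis-fused cyclobutane 7 (stepwise formal [2+2], not pericyclic); acid then re-ionises the strained donor–acceptor C–C bond of 7 at the benzylic carbon and the neighbouring carbonyl oxygen recloses anti to the methyl group, so the four-membered ring is expanded to the dihydrofuran (ring B), C2 is set trans to C3, and tautomerisation aromatises ring A without touching C3; the closest known reactions are the Lewis-acid-promoted [2+2] addition of propenylarenes to 2-alkoxy-1,4-benzoquinones with acid-induced cyclobutane-to-dihydrobenzofuran rearrangement, and oxazaborolidinium-catalysed quinone cycloadditions, neither shown enantioselectively for the parent quinone 6 with a propenylarene.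

**Step 5**
Reactants: 8 (2R,3R)-2-(3,4-dimethoxyphenyl)-3-methyl-2,3-dihydro-1-benzofuran-5-ol
Product: 9 (2R,3R)-2-(3,4-dimethoxyphenyl)-3-methyl-2,3-dihydro-1-benzofuran-5,6-dione
Conditions: 2-iodoxybenzoic acid (IBX, 1.1 equiv), DMF, 23 °C, 1 h; neutral work-up, used at once
Reagents that add atoms: 2-iodoxybenzoic acid, O=C1OI(=O)(O)c2ccccc12
Why: Regioselective ortho-oxygenation of an electron-rich phenol with IBX (aryloxy-iodane formation, intramolecular oxygen delivery to the less hindered ortho carbon C6, then oxidation of the bound catechol) gives the o-quinone under neutral conditions that leave C2 and C3 untouched.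

**Step 6**
Reactants: 9 (2R,3R)-2-(3,4-dimethoxyphenyl)-3-methyl-2,3-dihydro-1-benzofuran-5,6-dione; 10 prop-2-en-1-ylmagnesium bromide (allylmagnesium bromide)
Product: 13 (2R,3R,5S)-2-(3,4-dimethoxyphenyl)-5-hydroxy-3-methyl-5-(prop-2-en-1-yl)-2,3-dihydro-1-benzofuran-6(5H)-one, via allylboronate 11 (not isolated), via borate ester 12 (not isolated)
Conditions: 10, B(OiPr)3, Et2O, −78 °C → rt, then HCl in Et2O (1.0 equiv), filter; filtrate, 9, 3,3'-dibromo-1,1'-bi-2-naphthol (15 mol%, whichever enantiomer delivers the 5S alcohol), PhCF3/PhMe (3:1), −35 °C; pH 7 buffer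
Reagents that add atoms: none
Why: Proposed new method: the chiral diol exchanges for one isopropoxide of 11 to give a more Lewis-acidic chiral allylboronate that binds the C5 carbonyl of 9 (the more electrophilic one, because C6=O is a vinylogous ester through O1) while its free naphthol OH hydrogen-bonds to the neighbouring C6 carbonyl, and the allyl group is delivered through a closed six-membered chair transition state (allylboration) to one face of the flat ring A, so the catalyst alone sets C5 as S (allyl cis to the C2 aryl group) because the C2 and C3 substituents are too remote to bias either face; the closest known reaction is the chiral-biaryl-diol-catalysed asymmetric allylboration of simple ketones, not yet shown for an o-quinone.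

**Step 7**
Reactants: 13 (2R,3R,5S)-2-(3,4-dimethoxyphenyl)-5-hydroxy-3-methyl-5-(prop-2-en-1-yl)-2,3-dihydro-1-benzofuran-6(5H)-one
Product: 14 (2R,3R,5S)-2-(3,4-dimethoxyphenyl)-5-methoxy-3-methyl-5-(prop-2-en-1-yl)-2,3-dihydro-1-benzofuran-6(5H)-one (CNP0109840.1)
Conditions: MeI (20 equiv), Ag2O (3 equiv), 4 Å MS, CH2Cl2, 23 °C, dark; purification below 25 °C
Reagents that add atoms: iodomethane, CI
Why: Purdie-type O-methylation (MeI activated by Ag2O) of the tertiary α-hydroxy ketone proceeds without a free alkoxide, which avoids anionic oxy-Cope or α-ketol shifts of the allyl group, and keeps all three stereocentres because no bond to C5 is broken.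

**Compound list**
1 | benzene-1,2-diol (catechol) | Oc1ccccc1O | starting material
2 | 1,2-dimethoxybenzene | COc1ccccc1OC | intermediate
3 | 4-bromo-1,2-dimethoxybenzene | COc1ccc(Br)cc1OC | intermediate
4 | (E)-prop-1-en-1-ylboronic acid | C/C=C/B(O)O | starting material
5 | 1,2-dimethoxy-4-[(1E)-prop-1-en-1-yl]benzene | C/C=C/c1ccc(OC)c(OC)c1 | intermediate
6 | cyclohexa-2,5-diene-1,4-dione (p-benzoquinone) | O=C1C=CC(=O)C=C1 | starting material
7 | (1R,6S,7S,8S)-7-(3,4-dimethoxyphenyl)-8-methylbicyclo[4.2.0]oct-3-ene-2,5-dione (cis-fused, aryl endo, methyl exo) | O=C1C=CC(=O)[C@@H]2[C@H]1[C@@H](C)[C@@H]2c1ccc(OC)c(OC)c1 | intermediate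
8 | (2R,3R)-2-(3,4-dimethoxyphenyl)-3-methyl-2,3-dihydro-1-benzofuran-5-ol | Oc1ccc2O[C@@H](c3ccc(OC)c(OC)c3)[C@H](C)c2c1 | intermediate
9 | (2R,3R)-2-(3,4-dimethoxyphenyl)-3-methyl-2,3-dihydro-1-benzofuran-5,6-dione | O=C1C=C2C(=CC1=O)O[C@@H](c1ccc(OC)c(OC)c1)[C@@H]2C | intermediate
10 | prop-2-en-1-ylmagnesium bromide | C=CC[Mg]Br | starting material
11 | dipropan-2-yl prop-2-en-1-ylboronate (allyldiisopropoxyborane) | C=CCB(OC(C)C)OC(C)C | intermediate
12 | dipropan-2-yl (2R,3R,5S)-2-(3,4-dimethoxyphenyl)-3-methyl-6-oxo-5-(prop-2-en-1-yl)-2,3,5,6-tetrahydro-1-benzofuran-5-yl borate | C=CC[C@]1(OB(OC(C)C)OC(C)C)C=C2C(=CC1=O)O[C@@H](c1ccc(OC)c(OC)c1)[C@@H]2C | intermediate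
13 | (2R,3R,5S)-2-(3,4-dimethoxyphenyl)-5-hydroxy-3-methyl-5-(prop-2-en-1-yl)-2,3-dihydro-1-benzofuran-6(5H)-one | C=CC[C@]1(O)C=C2C(=CC1=O)O[C@@H](c1ccc(OC)c(OC)c1)[C@@H]2C | intermediate
14 | (2R,3R,5S)-2-(3,4-dimethoxyphenyl)-5-methoxy-3-methyl-5-(prop-2-en-1-yl)-2,3-dihydro-1-benzofuran-6(5H)-one | C=CC[C@]1(OC)C=C2C(=CC1=O)O[C@@H](c1ccc(OC)c(OC)c1)[C@@H]2C | target

**Step count and risks**
Total step count: 7. Longest linear sequence: 7 steps (1 → 2 → 3 → 5 → 8 → 9 → 13 → 14).

The three steps most likely to fail:

Step 4 (proposed new step). The parent quinone offers no second binding point, so the enantiomeric excess may be low; 5 may dimerise under acid; and the ion pair may close directly on oxygen. The fallback uses known chemistry, sets out from 6 and 3, and returns at 8. Organocatalytic α-arylation of propanal with 6 under (S)-2-[diphenyl(trimethylsilyloxy)methyl]pyrrolidine (10 mol%, EtOH/H2O, −20 °C; antipode chosen to give 3R) proceeds by enamine addition to the quinone, tautomerisation and hemiacetal closure, and gives (3R)-3-methyl-2,3-dihydro-1-benzofuran-2,5-diol F1. Bromide 3 and Mg turnings in THF give (3,4-dimethoxyphenyl)magnesium bromide F2. About 3.2 equiv of F2 are added to F1 at −40 °C (two equivalents are spent on the two OH groups; aqueous NH4Cl work-up) to give 2-[(1RS,2R)-1-(3,4-dimethoxyphenyl)-1-hydroxypropan-2-yl]benzene-1,4-diol F3. p-Toluenesulfonic acid (5 mol%) in CH2Cl2 at 0 °C ionises the benzylic alcohol, and the ortho phenol closes trans to the methyl group to give 8.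

Step 5. Quinone 9 can tautomerise through its C3–H to a quinone methide and on to the aromatic benzofuran-diol, which would destroy C2 and C3; some oxygenation at C4 is also possible. The fallback sets out from 8 and returns at 9. Magnesium-mediated ortho-formylation of 8 at the less hindered C6 (MgCl2, Et3N, paraformaldehyde, MeCN, reflux) gives (2R,3R)-2-(3,4-dimethoxyphenyl)-5-hydroxy-3-methyl-2,3-dihydro-1-benzofuran-6-carbaldehyde F4. Dakin oxidation (H2O2, NaOH, then acid work-up) gives (2R,3R)-2-(3,4-dimethoxyphenyl)-3-methyl-2,3-dihydro-1-benzofuran-5,6-diol F5, which can be stored. F5 is oxidised with Ag2O (Et2O, 0 °C) to 9 immediately before step 6.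

Step 6 (proposed new step). An uncatalysed background allylboration of the activated carbonyl would erode the C5 selectivity, and the quinone may be reduced by electron transfer. The fallback uses known chemistry, sets out from 9 and 10, and returns at 13. Grignard reagent 10 is added directly to 9 in THF at −78 °C (aqueous NH4Cl work-up); this plain 1,2-addition to the more electrophilic C5 carbonyl has no facial control and gives 13 together with about an equal amount of (2R,3R,5R)-2-(3,4-dimethoxyphenyl)-5-hydroxy-3-methyl-5-(prop-2-en-1-yl)-2,3-dihydro-1-benzofuran-6(5H)-one F6. The two diastereomers are separated by chromatography (preparative HPLC if needed), and 13 goes on to step 7.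

**Further compounds**
F1 | step 4 | (3R)-3-methyl-2,3-dihydro-1-benzofuran-2,5-diol | Oc1ccc2OC(O)[C@H](C)c2c1
F2 | step 4 | (3,4-dimethoxyphenyl)magnesium bromide | COc1ccc([Mg]Br)cc1OC
F3 | step 4 | 2-[(1RS,2R)-1-(3,4-dimethoxyphenyl)-1-hydroxypropan-2-yl]benzene-1,4-diol | C[C@@H](C(O)c1ccc(OC)c(OC)c1)c1cc(O)ccc1O
F4 | step 5 | (2R,3R)-2-(3,4-dimethoxyphenyl)-5-hydroxy-3-methyl-2,3-dihydro-1-benzofuran-6-carbaldehyde | O=Cc1cc2O[C@@H](c3ccc(OC)c(OC)c3)[C@H](C)c2cc1O
F5 | step 5 | (2R,3R)-2-(3,4-dimethoxyphenyl)-3-methyl-2,3-dihydro-1-benzofuran-5,6-diol | Oc1cc2O[C@@H](c3ccc(OC)c(OC)c3)[C@H](C)c2cc1O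
F6 | step 6 | (2R,3R,5R)-2-(3,4-dimethoxyphenyl)-5-hydroxy-3-methyl-5-(prop-2-en-1-yl)-2,3-dihydro-1-benzofuran-6(5H)-one | C=CC[C@@]1(O)C=C2C(=CC1=O)O[C@@H](c1ccc(OC)c(OC)c1)[C@@H]2C
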